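**Plan**

1. Retrosynthetic cuts: first the lactone C12–O bond together with C6–C7 (one chromium-mediated allylation/lactonisation that closes the ten-membered ring last), then the furanone ether bond O–C10, then C1–C2 (aldol), which separates a west C2–C6 Z-enone from an east C1/C7–C10 epoxy aldehyde.
2. Enabling feature: the ring oxygen of the 3(2H)-furanone (O–C3=C2–C1(=O)–C10) is the enol oxygen of a C1/C3 1,3-diketone, and the quaternary C10 it binds sits next to the oxygenated C9. C9 and C10 are therefore the two carbons of a trisubstituted epoxide, which the enol opens 5-exo at C10 to give the furanone ring, the quaternary centre and the C9 carbinol in one event.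
3. Forward order: Z-enone from but-2-yn-1-ol; epoxy aldehyde from (S)-glyceraldehyde acetonide; aldol and oxidation to the epoxy diketone; furanone ring; the east arm is grown into a Z-2-(bromomethyl)enoate and the west arm oxidised to the Z-enal; carbocycle and lactone close together.
4. Stereochemistry: C8 from the chiral pool; C9 and C10 from a Sharpless epoxidation (C10 inverted, C9 retained on ring closure); C6 and C7 from the chair-like chromium allylation under control of C8; the 4Z alkene from trans-hydroalumination/iodination of the alkyne.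

Key step: step 10

Remark: germacrane numbering (C1 to C15) is used for the target and all precursors; the glyceraldehyde acetonide is the commercial L-series (S) enantiomer, distilled before use.
Abbreviation: A = (2S)-5-[(Z)-4-(tert-butyldiphenylsilyloxy)but-2-en-2-yl]-2-methyl-3-oxo-2,3-dihydrofuran-2-yl.

**Route**

Step 1
Reactants: 1 but-2-yn-1-ol
Product: 3 (Z)-3-iodobut-2-en-1-ol, via cyclic vinylalanate 2 (not isolated)
Conditions: NaAlH2(OCH2CH2OMe)2 (Red-Al), THF, 0 °C to rt; then I2, THF, −78 °C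
Reagents that add atoms: iodine, [I][I]
Why: Hydroxyl-directed trans-hydroalumination of the propargylic alcohol puts aluminium on the distal alkyne carbon and iodinolysis with retention gives the Z-vinyl iodide, which fixes the C4=C5 geometry (C3 and C6 cis) of the target.

Step 2
Reactants: 3 (Z)-3-iodobut-2-en-1-ol
Product: 4 tert-butyl{[(Z)-3-iodobut-2-en-1-yl]oxy}diphenylsilane
Conditions: tBuPh2SiCl, imidazole, CH2Cl2, rt
Reagents that add atoms: tert-butyl(chloro)diphenylsilane, CC(C)(C)[Si](Cl)(c1ccccc1)c1ccccc1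
Why: Routine imidazole-promoted silylation of the primary alcohol gives an ether that survives the organolithium, aldol and acidic steps and is removed by fluoride in step 19.

Step 3
Reactants: 4 tert-butyl{[(Z)-3-iodobut-2-en-1-yl]oxy}diphenylsilane
Product: 6 (Z)-5-(tert-butyldiphenylsilyloxy)-3-methylpent-3-en-2-one, via vinyllithium 5 (not isolated)
Conditions: tBuLi (2.1 equiv), Et2O, −78 °C; then N-methoxy-N-methylacetamide, −78 to 0 °C
Reagents that add atoms: N-methoxy-N-methylacetamide, CC(=O)N(C)OC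
Why: Lithium–iodine exchange occurs with retention of the alkene geometry and the vinyllithium is acylated by the Weinreb amide (Nahm–Weinreb ketone synthesis), whose chelated tetrahedral intermediate stops the addition at the Z-enone.

Step 4
Reactants: 7 (S)-2,2-dimethyl-1,3-dioxolane-4-carbaldehyde
Product: 8 ethyl (E)-3-[(4R)-2,2-dimethyl-1,3-dioxolan-4-yl]-2-methylprop-2-enoate
Conditions: Ph3P=C(CH3)CO2Et, CH2Cl2, rt
Reagents that add atoms: ethyl 2-(triphenylphosphoranylidene)propanoate, CCOC(=O)C(C)=P(c1ccccc1)(c1ccccc1)c1ccccc1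
Why: Wittig olefination with the stabilised α-methyl ylide gives the E-trisubstituted enoate under neutral conditions that do not epimerise the α-alkoxy aldehyde, so C8 comes unchanged from the chiral pool.

Step 5
Reactants: 8 ethyl (E)-3-[(4R)-2,2-dimethyl-1,3-dioxolan-4-yl]-2-methylprop-2-enoate
Product: 9 (E)-3-[(4R)-2,2-dimethyl-1,3-dioxolan-4-yl]-2-methylprop-2-en-1-ol
Conditions: iBu2AlH (DIBAL-H), CH2Cl2, −78 °C
Reagents that add atoms: none
Why: DIBAL-H reduces the conjugated ester by 1,2-addition to the allylic alcohol needed for the directed epoxidation.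

Step 6
Reactants: 9 (E)-3-[(4R)-2,2-dimethyl-1,3-dioxolan-4-yl]-2-methylprop-2-en-1-ol
Product: 10 [(2S,3S)-3-[(4S)-2,2-dimethyl-1,3-dioxolan-4-yl]-2-methyloxiran-2-yl]methanol
Conditions: Ti(OiPr)4 (10 mol %), L-(+)-diethyl tartrate (12 mol %), tBuOOH, 4 Å molecular sieves, CH2Cl2, −20 °C
Reagents that add atoms: tert-butyl hydroperoxide, CC(C)(C)OO
Why: Katsuki–Sharpless asymmetric epoxidation: with L-(+)-tartrate the titanium-bound peroxide is delivered to the alkene face that gives the (2S,3S)-epoxy alcohol (reagent control, the usual sense for E-2-methylallylic alcohols), which sets C9 and the future C10.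

Step 7
Reactants: 10 [(2S,3S)-3-[(4S)-2,2-dimethyl-1,3-dioxolan-4-yl]-2-methyloxiran-2-yl]methanol
Product: 11 (2R,3S)-3-[(4S)-2,2-dimethyl-1,3-dioxolan-4-yl]-2-methyloxirane-2-carbaldehyde
Conditions: TEMPO (cat.), PhI(OAc)2, CH2Cl2, rt
Reagents that add atoms: none
Why: TEMPO-catalysed oxidation with PhI(OAc)2 converts the primary epoxy alcohol into the aldehyde under non-basic conditions, and the aldehyde has no α-hydrogen to epimerise.

Step 8
Reactants: 6 (Z)-5-(tert-butyldiphenylsilyloxy)-3-methylpent-3-en-2-one; 11 (2R,3S)-3-[(4S)-2,2-dimethyl-1,3-dioxolan-4-yl]-2-methyloxirane-2-carbaldehyde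
Product: 13 (Z)-6-(tert-butyldiphenylsilyloxy)-1-[(2S,3S)-3-[(4S)-2,2-dimethyl-1,3-dioxolan-4-yl]-2-methyloxiran-2-yl]-1-hydroxy-4-methylhex-4-en-3-one (C1 epimers), via lithium enolate 12 (not isolated)
Conditions: LiN(iPr)2 (LDA), THF, −78 °C; then 11, −78 °C; H2O quench
Reagents that add atoms: none
Why: Kinetic deprotonation of the methyl group gives the cross-conjugated lithium enolate, whose aldol addition to the non-enolisable epoxy aldehyde forms the C1–C2 bond and joins the two fragments; the C1 carbinol is formed as an epimer mixture that is removed by the next oxidation.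

Step 9
Reactants: 13 aldol adduct
Product: 14 (Z)-6-(tert-butyldiphenylsilyloxy)-1-[(2R,3S)-3-[(4S)-2,2-dimethyl-1,3-dioxolan-4-yl]-2-methyloxiran-2-yl]-4-methylhex-4-ene-1,3-dione
Conditions: Dess–Martin periodinane, CH2Cl2, 0 °C to rt
Reagents that add atoms: none
Why: Dess–Martin oxidation is the standard way to turn a β-hydroxy ketone into a 1,3-diketone without retro-aldol cleavage and leaves the epoxide, acetonide and silyl ether untouched.

Step 10
Reactants: 14 epoxy 1,3-diketone
Product: 15 (2S)-5-[(Z)-4-(tert-butyldiphenylsilyloxy)but-2-en-2-yl]-2-[(S)-[(4S)-2,2-dimethyl-1,3-dioxolan-4-yl](hydroxy)methyl]-2-methylfuran-3(2H)-one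
Conditions: (+)-camphor-10-sulfonic acid (10 mol %), CH2Cl2, 0 °C to rt
Reagents that add atoms: none
Why: Proposed new method: the enolised 1,3-diketone of 14 (C3–OH, C2=C3, C1=O) attacks through its C3 oxygen the acid-activated C9–C10 epoxide at the tertiary carbon C10, anti to the breaking C10–O bond, and loss of the proton gives the vinylogous ester directly. The closest known reactions are the 5-exo-tet O-alkylation of 1,3-diketone enols by tertiary α'-halides (a classical route to 2,2-dialkyl-3(2H)-furanones) and the acid-catalysed 5-exo cyclisation of hydroxy epoxides at their more substituted carbon; opening of an α,β-epoxy ketone in this way by a diketone enol has not been shown. The furanone ring closes in the 5-exo-tet mode (O, C3, C2, C1 and C10 in the ring, the epoxide oxygen leaving outside it). C10 is formed by inversion of the (R)-epoxide carbon set in the Sharpless step and becomes (S), while C9 keeps its oxygen and configuration and appears as the free (S)-carbinol. The step needs attack at C10 and not 6-endo attack at C9, and O- not C-alkylation: the spiro geometry of exo epoxide opening, the tertiary nature of C10 against a C9 deactivated by the adjacent dioxolane oxygen, and the impossibility of a three- or four-membered carbocycle should secure both, and a Brønsted acid is chosen because a chelating Lewis acid would hold both diketonate oxygens away from C10.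

Step 11
Reactants: 15 furanone alcohol
Product: 16 (S)-A-[(4S)-2,2-dimethyl-1,3-dioxolan-4-yl]methyl acetate
Conditions: Ac2O, pyridine, DMAP (cat.), CH2Cl2, rt
Reagents that add atoms: acetic anhydride, CC(=O)OC(C)=O
Why: DMAP-catalysed acetylation of the only free hydroxyl installs the C9 acetate of the target.

Step 12
Reactants: 16 acetate
Product: 17 (1S,2S)-1-A-2,3-dihydroxypropyl acetate
Conditions: AcOH/H2O (4:1), 40 °C
Reagents that add atoms: none
Why: Aqueous acetic acid hydrolyses the terminal isopropylidene acetal while the tert-butyldiphenylsilyl ether, the acetate and the vinylogous ester are stable.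

Step 13
Reactants: 17 diol
Product: 18 (1S,2S)-1-A-2-hydroxy-3-(triethylsilyloxy)propyl acetate
Conditions: Et3SiCl, imidazole, CH2Cl2, −40 °C
Reagents that add atoms: chlorotriethylsilane, CC[Si](Cl)(CC)CC
Why: Silylation at low temperature is selective for the primary C7 hydroxyl over the hindered secondary C8 hydroxyl.

Step 14
Reactants: 18 mono-silyl ether
Product: 19 (1S,2S)-1-acetoxy-1-A-3-(triethylsilyloxy)propan-2-yl 2-methylprop-2-enoate
Conditions: methacrylic anhydride, Et3N, DMAP, CH2Cl2, 0 °C to rt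
Reagents that add atoms: methacrylic anhydride, CC(=C)C(=O)OC(=O)C(C)=C
Why: DMAP-catalysed acylation with the anhydride esterifies the C8 hydroxyl and so installs the methacrylate of the target before the aldehyde is unveiled.

Step 15
Reactants: 19 methacrylate
Product: 20 (1S,2S)-1-acetoxy-1-A-3-hydroxypropan-2-yl 2-methylprop-2-enoate
Conditions: AcOH/THF/H2O (3:1:1), rt
Reagents that add atoms: none
Why: A primary triethylsilyl ether is cleaved by dilute acetic acid at room temperature under conditions that leave the tert-butyldiphenylsilyl ether and the three esters intact.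

Step 16
Reactants: 20 primary alcohol
Product: 21 (1S,2R)-1-acetoxy-1-A-3-oxopropan-2-yl 2-methylprop-2-enoate
Conditions: Dess–Martin periodinane, CH2Cl2, 0 °C
Reagents that add atoms: none
Why: Dess–Martin oxidation gives the α-acyloxy aldehyde under neutral conditions that avoid β-elimination of the C9 acetate; the aldehyde is used at once.

Step 17
Reactants: 21 aldehyde
Product: 22 methyl (4S,5S)-5-acetoxy-5-A-3-hydroxy-4-(methacryloyloxy)-2-methylidenepentanoate (C3 epimers)
Conditions: iBu2AlH, N-methylmorpholine N-oxide, methyl propiolate, THF, 0 °C; then 21, 0 °C to rt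
Reagents that add atoms: methyl propiolate, C#CC(=O)OC
Why: Vinylalumination: hydroalumination of methyl propiolate gives the α-aluminated acrylate, which adds to the aldehyde carbonyl and gives the Morita–Baylis–Hillman-type adduct without the amine base that would eliminate the β-acetate; the new C7 carbinol is an epimer mixture that disappears in step 18.

Step 18
Reactants: 22 allylic alcohol
Product: 23 methyl (2Z,4S,5S)-5-acetoxy-5-A-2-(bromomethyl)-4-(methacryloyloxy)pent-2-enoate
Conditions: N-bromosuccinimide, Me2S, CH2Cl2, 0 °C to rt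
Reagents that add atoms: N-bromosuccinimide, O=C1CCC(=O)N1Br
Why: Corey–Kim-type activation of the allylic alcohol and SN2' attack of bromide give the thermodynamically preferred Z-2-(bromomethyl)enoate, the standard conversion of Baylis–Hillman adducts into allylic bromides.

Step 19
Reactants: 23 allylic bromide
Product: 24 methyl (2Z,4S,5S)-5-acetoxy-2-(bromomethyl)-5-[(2S)-5-[(Z)-4-hydroxybut-2-en-2-yl]-2-methyl-3-oxo-2,3-dihydrofuran-2-yl]-4-(methacryloyloxy)pent-2-enoate
Conditions: HF·pyridine, pyridine/THF, 0 °C to rt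
Reagents that add atoms: none
Why: Fluoride cleaves the silyl ether selectively in the presence of the esters and the allylic bromide and frees the C6 allylic alcohol.

Step 20
Reactants: 24 allylic alcohol
Product: 25 methyl (2Z,4S,5S)-5-acetoxy-2-(bromomethyl)-4-(methacryloyloxy)-5-[(2S)-2-methyl-3-oxo-5-[(Z)-4-oxobut-2-en-2-yl]-2,3-dihydrofuran-2-yl]pent-2-enoate
Conditions: Dess–Martin periodinane, CH2Cl2, 0 °C
Reagents that add atoms: none
Why: Dess–Martin oxidation of the allylic alcohol gives the Z-enal quickly and without base, so the C4=C5 geometry is kept; the enal is cyclised directly.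

Step 21
Reactants: 25 bromo enal
Product: 27 (6R,7S,8S,9S,10S)-9-acetoxy-1-oxo-3,10-epoxygermacra-2,4(Z),11(13)-trien-12,6-olid-8-yl 2-methylprop-2-enoate (CNP0365569.2), via seco hydroxy ester 26 (not isolated)
Conditions: CrCl2 (10 equiv), THF, rt, slow addition of 25 (final 1 mM); aq. NH4Cl work-up
Reagents that add atoms: none
Why: Intramolecular Nozaki–Hiyama (chromium Barbier) allylation: the allylchromium formed from the bromide adds through C7 to the C6 aldehyde in a chair-like six-membered transition state that should give the anti (6R,7S) adduct, with A1,3 strain across the fully substituted C11 holding the C8 hydrogen in the allyl plane so that C6 bonds anti to the C8–C9 bond, and the chromium alkoxide then closes the trans-fused α-methylene-γ-lactone on the methyl ester.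

**Compound list**

1 | but-2-yn-1-ol | CC#CCO | starting material
2 | sodium 2,2-bis(2-methoxyethoxy)-3-methyl-2,5-dihydro-1,2-oxaluminol-2-uide (cyclic Z-vinylalanate) | CC1=CCO[Al-]1(OCCOC)OCCOC.[Na+] | intermediate
3 | (Z)-3-iodobut-2-en-1-ol | C/C(I)=C/CO | intermediate
4 | tert-butyl{[(Z)-3-iodobut-2-en-1-yl]oxy}diphenylsilane | C/C(I)=C/CO[Si](c1ccccc1)(c1ccccc1)C(C)(C)C | intermediate
5 | [(E)-4-(tert-butyldiphenylsilyloxy)but-2-en-2-yl]lithium | [Li]/C(C)=C\CO[Si](c1ccccc1)(c1ccccc1)C(C)(C)C | intermediate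
6 | (Z)-5-(tert-butyldiphenylsilyloxy)-3-methylpent-3-en-2-one | CC(=O)/C(C)=C\CO[Si](c1ccccc1)(c1ccccc1)C(C)(C)C | intermediate
7 | (S)-2,2-dimethyl-1,3-dioxolane-4-carbaldehyde (2,3-O-isopropylidene-L-glyceraldehyde) | O=C[C@@H]1COC(C)(C)O1 | starting material
8 | ethyl (E)-3-[(4R)-2,2-dimethyl-1,3-dioxolan-4-yl]-2-methylprop-2-enoate | CCOC(=O)/C(C)=C/[C@@H]1COC(C)(C)O1 | intermediate
9 | (E)-3-[(4R)-2,2-dimethyl-1,3-dioxolan-4-yl]-2-methylprop-2-en-1-ol | OC/C(C)=C/[C@@H]1COC(C)(C)O1 | intermediate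
10 | [(2S,3S)-3-[(4S)-2,2-dimethyl-1,3-dioxolan-4-yl]-2-methyloxiran-2-yl]methanol | OC[C@]1(C)O[C@H]1[C@@H]2COC(C)(C)O2 | intermediate
11 | (2R,3S)-3-[(4S)-2,2-dimethyl-1,3-dioxolan-4-yl]-2-methyloxirane-2-carbaldehyde | O=C[C@]1(C)O[C@H]1[C@@H]2COC(C)(C)O2 | intermediate
12 | lithium (Z)-5-(tert-butyldiphenylsilyloxy)-3-methylpenta-1,3-dien-2-olate (kinetic enolate of 6) | [Li]OC(=C)/C(C)=C\CO[Si](c1ccccc1)(c1ccccc1)C(C)(C)C | intermediate
13 | (Z)-6-(tert-butyldiphenylsilyloxy)-1-[(2S,3S)-3-[(4S)-2,2-dimethyl-1,3-dioxolan-4-yl]-2-methyloxiran-2-yl]-1-hydroxy-4-methylhex-4-en-3-one (C1 epimers) | CC(C)(C)[Si](c1ccccc1)(c1ccccc1)OC/C=C(/C)C(=O)CC(O)[C@]1(C)O[C@H]1[C@@H]2COC(C)(C)O2 | intermediate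
14 | (Z)-6-(tert-butyldiphenylsilyloxy)-1-[(2R,3S)-3-[(4S)-2,2-dimethyl-1,3-dioxolan-4-yl]-2-methyloxiran-2-yl]-4-methylhex-4-ene-1,3-dione | CC(C)(C)[Si](c1ccccc1)(c1ccccc1)OC/C=C(/C)C(=O)CC(=O)[C@]1(C)O[C@H]1[C@@H]2COC(C)(C)O2 | intermediate
15 | (2S)-5-[(Z)-4-(tert-butyldiphenylsilyloxy)but-2-en-2-yl]-2-[(S)-[(4S)-2,2-dimethyl-1,3-dioxolan-4-yl](hydroxy)methyl]-2-methylfuran-3(2H)-one | CC(C)(C)[Si](c1ccccc1)(c1ccccc1)OC/C=C(/C)C1=CC(=O)[C@@](C)(O1)[C@@H](O)[C@@H]2COC(C)(C)O2 | intermediate
16 | (S)-A-[(4S)-2,2-dimethyl-1,3-dioxolan-4-yl]methyl acetate | CC(C)(C)[Si](c1ccccc1)(c1ccccc1)OC/C=C(/C)C1=CC(=O)[C@@](C)(O1)[C@@H](OC(C)=O)[C@@H]2COC(C)(C)O2 | intermediate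
17 | (1S,2S)-1-A-2,3-dihydroxypropyl acetate | CC(C)(C)[Si](c1ccccc1)(c1ccccc1)OC/C=C(/C)C1=CC(=O)[C@@](C)(O1)[C@@H](OC(C)=O)[C@@H](O)CO | intermediate
18 | (1S,2S)-1-A-2-hydroxy-3-(triethylsilyloxy)propyl acetate | CC(C)(C)[Si](c1ccccc1)(c1ccccc1)OC/C=C(/C)C1=CC(=O)[C@@](C)(O1)[C@@H](OC(C)=O)[C@@H](O)CO[Si](CC)(CC)CC | intermediate
19 | (1S,2S)-1-acetoxy-1-A-3-(triethylsilyloxy)propan-2-yl 2-methylprop-2-enoate | CC(C)(C)[Si](c1ccccc1)(c1ccccc1)OC/C=C(/C)C1=CC(=O)[C@@](C)(O1)[C@@H](OC(C)=O)[C@@H](OC(=O)C(C)=C)CO[Si](CC)(CC)CC | intermediate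
20 | (1S,2S)-1-acetoxy-1-A-3-hydroxypropan-2-yl 2-methylprop-2-enoate | CC(C)(C)[Si](c1ccccc1)(c1ccccc1)OC/C=C(/C)C1=CC(=O)[C@@](C)(O1)[C@@H](OC(C)=O)[C@@H](OC(=O)C(C)=C)CO | intermediate
21 | (1S,2R)-1-acetoxy-1-A-3-oxopropan-2-yl 2-methylprop-2-enoate | CC(C)(C)[Si](c1ccccc1)(c1ccccc1)OC/C=C(/C)C1=CC(=O)[C@@](C)(O1)[C@@H](OC(C)=O)[C@@H](OC(=O)C(C)=C)C=O | intermediate
22 | methyl (4S,5S)-5-acetoxy-5-A-3-hydroxy-4-(methacryloyloxy)-2-methylidenepentanoate (C3 epimers) | CC(C)(C)[Si](c1ccccc1)(c1ccccc1)OC/C=C(/C)C1=CC(=O)[C@@](C)(O1)[C@@H](OC(C)=O)[C@@H](OC(=O)C(C)=C)C(O)C(=C)C(=O)OC | intermediate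
23 | methyl (2Z,4S,5S)-5-acetoxy-5-A-2-(bromomethyl)-4-(methacryloyloxy)pent-2-enoate | CC(C)(C)[Si](c1ccccc1)(c1ccccc1)OC/C=C(/C)C1=CC(=O)[C@@](C)(O1)[C@@H](OC(C)=O)[C@@H](OC(=O)C(C)=C)/C=C(CBr)/C(=O)OC | intermediate
24 | methyl (2Z,4S,5S)-5-acetoxy-2-(bromomethyl)-5-[(2S)-5-[(Z)-4-hydroxybut-2-en-2-yl]-2-methyl-3-oxo-2,3-dihydrofuran-2-yl]-4-(methacryloyloxy)pent-2-enoate | OC/C=C(/C)C1=CC(=O)[C@@](C)(O1)[C@@H](OC(C)=O)[C@@H](OC(=O)C(C)=C)/C=C(CBr)/C(=O)OC | intermediate
25 | methyl (2Z,4S,5S)-5-acetoxy-2-(bromomethyl)-4-(methacryloyloxy)-5-[(2S)-2-methyl-3-oxo-5-[(Z)-4-oxobut-2-en-2-yl]-2,3-dihydrofuran-2-yl]pent-2-enoate | O=C/C=C(/C)C1=CC(=O)[C@@](C)(O1)[C@@H](OC(C)=O)[C@@H](OC(=O)C(C)=C)/C=C(CBr)/C(=O)OC | intermediate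
26 | methyl 2-[(6R,7S,8S,9S,10S)-9-acetoxy-6-hydroxy-8-(methacryloyloxy)-1-oxo-3,10-epoxygermacra-2,4(Z)-dien-7-yl]prop-2-enoate (seco hydroxy ester, present as its chromium alkoxide) | C=C(C)C(=O)O[C@H]1[C@@H](C(=C)C(=O)OC)[C@H](O)/C=C(/C)C2=CC(=O)[C@@](C)(O2)[C@H]1OC(C)=O | intermediate
27 | (6R,7S,8S,9S,10S)-9-acetoxy-1-oxo-3,10-epoxygermacra-2,4(Z),11(13)-trien-12,6-olid-8-yl 2-methylprop-2-enoate (CNP0365569.2) | C=C(C)C(=O)O[C@H]1[C@H]2C(=C)C(=O)O[C@@H]2/C=C(/C)C2=CC(=O)[C@@](C)(O2)[C@H]1OC(C)=O | target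

**Totals and risks**

Total step count: 21 (3 for the west fragment, 4 for the east fragment, 14 after their union).
Longest linear sequence: 18 steps (steps 4 to 21, from aldehyde 7).

Steps most likely to fail:

Step 10 (key step). What may go wrong: the α-carbonyl group may retard bond breaking at C10, so that 6-endo opening at C9, acyl migration of the epoxy ketone or simple non-reaction takes over. The fallback runs the same epoxide opening one oxidation level lower, where it is a routine hydroxy-epoxide cyclisation, and restores the furanone afterwards; it sets out from 13 and comes back at 16. Aldol adduct 13 is silylated (Et3SiCl, imidazole, DMF) to the C1 triethylsilyl ether F1. Luche reduction of the enone (NaBH4, CeCl3·7H2O, MeOH, −40 °C) gives the C3 allylic alcohol F2 as an epimer mixture that converges later. Catalytic camphorsulfonic acid in CH2Cl2 closes the tetrahydrofuran F3 by 5-exo attack of the C3 hydroxyl on C10 with inversion, C10 no longer being α to a carbonyl. Ac2O/pyridine/DMAP gives the C9 acetate F4. HF·pyridine at 0 °C removes the triethylsilyl group to give the C1 alcohol F5. Dess–Martin oxidation gives the dihydrofuran-3(2H)-one F6, and dehydrogenation across C2–C3 (IBX, DMSO, 65 °C) restores the furanone and delivers 16.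

Step 21. What may go wrong: intermolecular allylation to oligomers, Z-to-E isomerisation of the enal before ring closure, or poor facial selectivity in the ten-membered transition state. The fallback closes the ring from the alcohol oxidation level under catalyst control; it sets out from 22 and comes back at 27. Alcohol 22 is converted into its C7 methyl carbonate F7 (ClCO2Me, pyridine, CH2Cl2, 0 °C) and desilylated (HF·pyridine, pyridine/THF) to the C6 allylic alcohol F8. An iridium-catalysed transfer-hydrogenative 2-(alkoxycarbonyl)allylation is then applied: [Ir(cod)Cl]2, the SEGPHOS enantiomer matched to C8, 4-cyano-3-nitrobenzoic acid, Cs2CO3, THF, 60 °C. It dehydrogenates the C6 carbinol on the metal, adds the π-allyliridium through C7 in a closed chair transition state (anti) and lactonises to 27, so that neither the free Z-enal nor the allylic bromide is handled.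

Step 17. What may go wrong: loss of the C9 acetate by β-elimination, epimerisation at C8 of the α-acyloxy aldehyde, or reduction of the aldehyde by residual hydride. The fallback replaces the vinylmetal addition by an aldol/elimination sequence; it sets out from 21 and comes back at 22. Mukaiyama aldol addition of the trimethylsilyl ketene acetal of methyl 3-(phenylselanyl)propanoate to 21 (BF3·OEt2, CH2Cl2, −78 °C) gives the β-hydroxy α-(phenylselanylmethyl) ester F9. Oxidation to the selenoxide (H2O2, pyridine, CH2Cl2, 0 °C) and syn-elimination towards C11 gives 22.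

Further compounds
F1 | step 10 | C1 triethylsilyl ether of 13 (all other centres as in 13) | CC(C)(C)[Si](c1ccccc1)(c1ccccc1)OC/C=C(/C)C(=O)CC(O[Si](CC)(CC)CC)[C@]1(C)O[C@H]1[C@@H]2COC(C)(C)O2
F2 | step 10 | C3 allylic alcohol from F1 (C1 and C3 epimers, other centres as in 13) | CC(C)(C)[Si](c1ccccc1)(c1ccccc1)OC/C=C(/C)C(O)CC(O[Si](CC)(CC)CC)[C@]1(C)O[C@H]1[C@@H]2COC(C)(C)O2
F3 | step 10 | tetrahydrofuran with ring O–C3–C2–C1–C10, C1 triethylsilyl ether and free C9 hydroxyl (C8, C9, C10 as in 15) | CC(C)(C)[Si](c1ccccc1)(c1ccccc1)OC/C=C(/C)C1CC(O[Si](CC)(CC)CC)[C@@](C)(O1)[C@@H](O)[C@@H]2COC(C)(C)O2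
F4 | step 10 | C9 acetate of F3 | CC(C)(C)[Si](c1ccccc1)(c1ccccc1)OC/C=C(/C)C1CC(O[Si](CC)(CC)CC)[C@@](C)(O1)[C@@H](OC(C)=O)[C@@H]2COC(C)(C)O2
F5 | step 10 | C1 alcohol from F4 | CC(C)(C)[Si](c1ccccc1)(c1ccccc1)OC/C=C(/C)C1CC(O)[C@@](C)(O1)[C@@H](OC(C)=O)[C@@H]2COC(C)(C)O2
F6 | step 10 | dihydrofuran-3(2H)-one, the C2–C3 saturated analogue of 16 (C8, C9, C10 as in 16) | CC(C)(C)[Si](c1ccccc1)(c1ccccc1)OC/C=C(/C)C1CC(=O)[C@@](C)(O1)[C@@H](OC(C)=O)[C@@H]2COC(C)(C)O2
F7 | step 21 | C7 methyl carbonate of 22 | CC(C)(C)[Si](c1ccccc1)(c1ccccc1)OC/C=C(/C)C1=CC(=O)[C@@](C)(O1)[C@@H](OC(C)=O)[C@@H](OC(=O)C(C)=C)C(OC(=O)OC)C(=C)C(=O)OC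
F8 | step 21 | C6 allylic alcohol from F7 (silyl ether removed) | OC/C=C(/C)C1=CC(=O)[C@@](C)(O1)[C@@H](OC(C)=O)[C@@H](OC(=O)C(C)=C)C(OC(=O)OC)C(=C)C(=O)OC
F9 | step 17 | methyl 3-hydroxy-2-(phenylselanylmethyl) ester, the aldol adduct of 21 (C7 and C11 epimers) | CC(C)(C)[Si](c1ccccc1)(c1ccccc1)OC/C=C(/C)C1=CC(=O)[C@@](C)(O1)[C@@H](OC(C)=O)[C@@H](OC(=O)C(C)=C)C(O)C(C[Se]c1ccccc1)C(=O)OC
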